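**Plan**
1. Retrosynthesis: cut the stilbene aryl–vinyl bond (Heck), return the ring C olefin and stereocentre to an allylic alcohol by a reductive 1,3-transposition, cut the bond between ring C and its benzylic CH2 (carbonyl addition with transposition), then cut ring C bonds C5–C6 and C1–C2 in one annulation.
2. Enabling feature (ring C numbering: C1 = stereocentre, C2 = methyl-bearing olefinic carbon, C3 = olefinic CH, C6 = CMe2): the C1–C2–C3 allylic triad next to quaternary C6 is a masked 2-methyl-1,3-dione flanked by a gem-dimethyl carbon, the retron of a Michael–Claisen annulation of an isobutyrate donor with ethyl vinyl ketone.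
3. Forward order: ring C first (one-pot Mukaiyama–Michael/Claisen), then attachment of the ring A benzyl unit, reduction, transposition, ring B via Heck coupling, global deprotection.
4. Stereochemistry: a Corey–Bakshi–Shibata reduction sets a (1R)-carbinol at C3; Mitsunobu inversion and suprafacial retro-ene loss of N2 transfer it to C1 (S). The (E)-olefin comes from the Heck step.
5. Helpers: the C3 oxygen drives the annulation and directs the transposition, then leaves; the phenols travel as methoxymethyl ethers.

Key step: step 1

Assumption: the silyl ketene acetal, ethyl vinyl ketone, 5-bromosalicyl alcohol, 3,5-dihydroxybenzaldehyde and all reagents are taken as commercial.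

**Step 1**
Reactants: 1 1-methoxy-2-methyl-1-(trimethylsilyloxy)prop-1-ene; 2 pent-1-en-3-one (ethyl vinyl ketone)
Product: 5 2,4,4-trimethylcyclohexane-1,3-dione, via silyl enol ether 3 (not isolated), via potassium enolate 4 (not isolated)
Conditions: Sc(OTf)3 (5 mol %), CH2Cl2, −78 → 0 °C; solvent exchanged for THF in the same flask; KOtBu (1.2 equiv), 0 °C → reflux; 1 M HCl work-up
Reagents that add atoms: none
Why: Mechanism: Sc(OTf)3 activates the enone and the ketene acetal carbon attacks the terminal CH2 of 2 (Mukaiyama–Michael addition, first bond CH2–CMe2) with silyl transfer to give 3; KOtBu then cleaves the O–Si bond, the potassium enolates equilibrate by proton transfer, and the ethyl-side enolate 4 attacks the methyl ester (Claisen condensation, second bond C(Me)–C(=O)) with loss of methoxide. The closest known reaction type is the Michael–Claisen annulation that gives dimedone, together with the base cyclisation of δ-keto esters to dihydroresorcinols. The single ring closes in the 6-(enolendo)-exo-trig mode. No stereocentre survives, because C2 of the dione is enolised and is made planar again later. The step needs 1,4- over 1,2-addition and one cyclisation regiochemistry: the soft, fully substituted ketene acetal should add in the conjugate sense, only the ethyl-side enolate can reach the ester through a six-membered transition state (the other enolate would close a four-membered ring), and the gem-dimethyl group blocks ester enolisation and speeds closure (Thorpe–Ingold effect). Irreversible formation of the diketonate anion should pull the equilibria towards 5.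

**Step 2**
Reactants: 5 2,4,4-trimethylcyclohexane-1,3-dione
Product: 6 3-(2-methylpropoxy)-2,6,6-trimethylcyclohex-2-en-1-one
Conditions: 2-methylpropan-1-ol (5 equiv), TsOH·H2O (5 mol %), toluene, reflux, Dean–Stark trap; chromatography
Reagents that add atoms: 2-methylpropan-1-ol (isobutanol), CC(C)CO
Why: Acid-catalysed enol etherification of a cyclic 1,3-dione (vinylogous esterification with azeotropic removal of water) should take place mainly at the carbonyl remote from the gem-dimethyl group for steric reasons, leaving the hindered carbonyl as the ketone of the vinylogous ester, and the minor regioisomer is removed by chromatography.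

**Step 3**
Reactants: 7 4-bromo-2-(hydroxymethyl)phenol
Product: 8 [5-bromo-2-(methoxymethoxy)phenyl]methanol
Conditions: chloromethyl methyl ether (1.1 equiv), K2CO3, acetone, 0 °C → rt
Reagents that add atoms: chloromethyl methyl ether, COCCl
Why: Williamson-type O-alkylation in which K2CO3 deprotonates only the phenol, so the phenoxide should be alkylated selectively in the presence of the benzylic alcohol.

**Step 4**
Reactants: 8 [5-bromo-2-(methoxymethoxy)phenyl]methanol
Product: 9 4-bromo-2-(chloromethyl)-1-(methoxymethoxy)benzene
Conditions: PPh3, N-chlorosuccinimide, THF, 0 °C → rt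
Reagents that add atoms: N-chlorosuccinimide, O=C1CCC(=O)N1Cl
Why: Appel-type chlorination, in which the chlorophosphonium species activates the benzylic alcohol for SN2 displacement by chloride under neutral conditions that spare the acetal.

**Step 5**
Reactants: 9 4-bromo-2-(chloromethyl)-1-(methoxymethoxy)benzene; 6 3-(2-methylpropoxy)-2,6,6-trimethylcyclohex-2-en-1-one
Product: 12 3-{[5-bromo-2-(methoxymethoxy)phenyl]methyl}-2,4,4-trimethylcyclohex-2-en-1-one, via benzylic Grignard reagent 10 (not isolated), via magnesium alkoxide adduct 11 (not isolated)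
Conditions: Mg turnings, Et2O, 0 °C (slow addition of 9); then 6, LaCl3·2LiCl (1 equiv), THF, 0 °C → rt; then 1 M HCl, THF, 0 °C, short contact
Reagents that add atoms: water, O
Why: Stork–Danheiser alkylative carbonyl transposition, in which magnesium should insert into the benzylic C–Cl bond far faster than into the aryl C–Br bond, the benzylic Grignard reagent adds 1,2 to the Lewis-acid-activated vinylogous ester carbonyl, and brief dilute acid ionises the tertiary allylic alcohol and hydrolyses the enol ether to the transposed enone without cleaving the aryl acetal.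

**Step 6**
Reactants: 12 3-{[5-bromo-2-(methoxymethoxy)phenyl]methyl}-2,4,4-trimethylcyclohex-2-en-1-one
Product: 13 (1R)-3-{[5-bromo-2-(methoxymethoxy)phenyl]methyl}-2,4,4-trimethylcyclohex-2-en-1-ol
Conditions: (S)-2-methyl-CBS-oxazaborolidine (20 mol %), BH3·SMe2, THF, −20 °C; MeOH quench, aqueous work-up
Reagents that add atoms: none
Why: Corey–Bakshi–Shibata reduction, in which the methyl-substituted olefinic carbon acts as the large group and the ring CH2 as the small one in the catalyst–borane–ketone complex, so the (S)-catalyst should deliver hydride to give the (1R)-alcohol as with other 2-substituted cyclohex-2-enones.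

**Step 7**
Reactants: 13 (1R)-3-{[5-bromo-2-(methoxymethoxy)phenyl]methyl}-2,4,4-trimethylcyclohex-2-en-1-ol
Product: 16 4-bromo-1-(methoxymethoxy)-2-{[(1S)-2,6,6-trimethylcyclohex-2-en-1-yl]methyl}benzene, via sulfonylhydrazine adduct 14 (not isolated), via allylic diazene 15 (not isolated)
Conditions: PPh3, diethyl azodicarboxylate, 2-nitrobenzenesulfonylhydrazide, THF, −30 °C; then warm to rt
Reagents that add atoms: none
Why: Reductive 1,3-transposition of an allylic alcohol (Mitsunobu displacement by the sulfonylhydrazide with inversion, loss of sulfinic acid to the allylic diazene, suprafacial retro-ene loss of N2), which should deliver hydrogen to the benzyl-bearing carbon on the face opposite to the original hydroxyl, so setting the (S) stereocentre and placing the double bond between the methyl-bearing carbon and the former carbinol carbon.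

**Step 8**
Reactants: 17 3,5-dihydroxybenzaldehyde
Product: 18 3,5-bis(methoxymethoxy)benzaldehyde
Conditions: chloromethyl methyl ether (2.5 equiv), K2CO3, acetone, reflux
Reagents that add atoms: chloromethyl methyl ether, COCCl
Why: Double Williamson-type O-alkylation of the two phenoxides, which leaves the aldehyde untouched.

**Step 9**
Reactants: 18 3,5-bis(methoxymethoxy)benzaldehyde
Product: 19 1-ethenyl-3,5-bis(methoxymethoxy)benzene
Conditions: methyltriphenylphosphonium bromide, KOtBu, THF, 0 °C → rt
Reagents that add atoms: methyltriphenylphosphonium bromide, C[P+](c1ccccc1)(c1ccccc1)c1ccccc1.[Br-]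
Why: Wittig methylenation of an aromatic aldehyde with the non-stabilised ylide, under basic conditions that the acetals tolerate.

**Step 10**
Reactants: 16 4-bromo-1-(methoxymethoxy)-2-{[(1S)-2,6,6-trimethylcyclohex-2-en-1-yl]methyl}benzene; 19 1-ethenyl-3,5-bis(methoxymethoxy)benzene
Product: 20 1-[(E)-2-[3,5-bis(methoxymethoxy)phenyl]ethenyl]-4-(methoxymethoxy)-3-{[(1S)-2,6,6-trimethylcyclohex-2-en-1-yl]methyl}benzene
Conditions: Pd2(dba)3 (2.5 mol %), P(t-Bu)3 (10 mol %), Cs2CO3, 1,4-dioxane, 100 °C
Reagents that add atoms: none
Why: Mizoroki–Heck reaction, in which oxidative addition of the aryl bromide to zerovalent palladium, insertion of the styrene at its terminal carbon and syn β-hydride elimination should give the (E)-stilbene, while the hindered trisubstituted ring alkene does not compete and the non-acidic stereocentre is untouched by the carbonate base.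

**Step 11**
Reactants: 20 1-[(E)-2-[3,5-bis(methoxymethoxy)phenyl]ethenyl]-4-(methoxymethoxy)-3-{[(1S)-2,6,6-trimethylcyclohex-2-en-1-yl]methyl}benzene
Product: 21 5-[(E)-2-(4-hydroxy-3-{[(1S)-2,6,6-trimethylcyclohex-2-en-1-yl]methyl}phenyl)ethenyl]benzene-1,3-diol
Conditions: TsOH·H2O (0.5 equiv), MeOH, rt
Reagents that add atoms: none
Why: Acid-catalysed acetal exchange with methanol should cleave all three methoxymethyl ethers at room temperature, conditions mild enough for a trisubstituted alkene next to a free phenol, so that cyclisation of the ring A phenol onto the ring C alkene should not compete.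

**Compound list**
1 | 1-methoxy-2-methyl-1-(trimethylsilyloxy)prop-1-ene | COC(O[Si](C)(C)C)=C(C)C | starting material
2 | pent-1-en-3-one (ethyl vinyl ketone) | CCC(=O)C=C | starting material
3 | methyl (Z)-2,2-dimethyl-5-(trimethylsilyloxy)hept-4-enoate | COC(=O)C(C)(C)C/C=C(/CC)O[Si](C)(C)C | intermediate
4 | potassium (Z)-7-methoxy-6,6-dimethyl-7-oxohept-2-en-3-olate (ethyl-side enolate of methyl 2,2-dimethyl-5-oxoheptanoate; geometry immaterial) | COC(=O)C(C)(C)CC/C([O-])=C/C.[K+] | intermediate
5 | 2,4,4-trimethylcyclohexane-1,3-dione (C2 enolisable, no fixed configuration) | CC1C(=O)CCC(C)(C)C1=O | intermediate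
6 | 3-(2-methylpropoxy)-2,6,6-trimethylcyclohex-2-en-1-one | CC1=C(OCC(C)C)CCC(C)(C)C1=O | intermediate
7 | 4-bromo-2-(hydroxymethyl)phenol (5-bromosalicyl alcohol) | OCc1cc(Br)ccc1O | starting material
8 | [5-bromo-2-(methoxymethoxy)phenyl]methanol | OCc1cc(Br)ccc1OCOC | intermediate
9 | 4-bromo-2-(chloromethyl)-1-(methoxymethoxy)benzene | ClCc1cc(Br)ccc1OCOC | intermediate
10 | {[5-bromo-2-(methoxymethoxy)phenyl]methyl}magnesium chloride | Cl[Mg]Cc1cc(Br)ccc1OCOC | intermediate
11 | chloromagnesium 1-{[5-bromo-2-(methoxymethoxy)phenyl]methyl}-3-(2-methylpropoxy)-2,6,6-trimethylcyclohex-2-en-1-olate (racemic) | CC1=C(OCC(C)C)CCC(C)(C)C1(Cc2cc(Br)ccc2OCOC)O[Mg]Cl | intermediate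
12 | 3-{[5-bromo-2-(methoxymethoxy)phenyl]methyl}-2,4,4-trimethylcyclohex-2-en-1-one | CC1=C(Cc2cc(Br)ccc2OCOC)C(C)(C)CCC1=O | intermediate
13 | (1R)-3-{[5-bromo-2-(methoxymethoxy)phenyl]methyl}-2,4,4-trimethylcyclohex-2-en-1-ol | O[C@@H]1CCC(C)(C)C(Cc2cc(Br)ccc2OCOC)=C1C | intermediate
14 | 1-[(1S)-3-{[5-bromo-2-(methoxymethoxy)phenyl]methyl}-2,4,4-trimethylcyclohex-2-en-1-yl]-1-(2-nitrophenylsulfonyl)hydrazine | NN([C@H]1CCC(C)(C)C(Cc2cc(Br)ccc2OCOC)=C1C)S(=O)(=O)c1ccccc1[N+](=O)[O-] | intermediate
15 | [(1S)-3-{[5-bromo-2-(methoxymethoxy)phenyl]methyl}-2,4,4-trimethylcyclohex-2-en-1-yl]diazene | N=N[C@H]1CCC(C)(C)C(Cc2cc(Br)ccc2OCOC)=C1C | intermediate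
16 | 4-bromo-1-(methoxymethoxy)-2-{[(1S)-2,6,6-trimethylcyclohex-2-en-1-yl]methyl}benzene | CC1=CCCC(C)(C)[C@@H]1Cc1cc(Br)ccc1OCOC | intermediate
17 | 3,5-dihydroxybenzaldehyde | O=Cc1cc(O)cc(O)c1 | starting material
18 | 3,5-bis(methoxymethoxy)benzaldehyde | O=Cc1cc(OCOC)cc(OCOC)c1 | intermediate
19 | 1-ethenyl-3,5-bis(methoxymethoxy)benzene | C=Cc1cc(OCOC)cc(OCOC)c1 | intermediate
20 | 1-[(E)-2-[3,5-bis(methoxymethoxy)phenyl]ethenyl]-4-(methoxymethoxy)-3-{[(1S)-2,6,6-trimethylcyclohex-2-en-1-yl]methyl}benzene | CC1=CCCC(C)(C)[C@@H]1Cc1cc(/C=C/c2cc(OCOC)cc(OCOC)c2)ccc1OCOC | intermediate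
21 | 5-[(E)-2-(4-hydroxy-3-{[(1S)-2,6,6-trimethylcyclohex-2-en-1-yl]methyl}phenyl)ethenyl]benzene-1,3-diol | CC1=CCCC(C)(C)[C@@H]1Cc1cc(/C=C/c2cc(O)cc(O)c2)ccc1O | target

**Totals and risks**
Total step count: 11. Longest linear sequence: 7 steps (steps 1, 2, 5, 6, 7, 10, 11).

Steps most likely to fail:

Step 7. The SN2 attack of the sulfonylhydrazide on a secondary allylic carbinol flanked by a fully substituted olefinic carbon may be slow. Elimination to a diene could then compete, or ionisation with attack from both faces could erode the chirality transfer. Fallback (sets out from 13, returns at 20): 13 is first coupled with 19 under the conditions of step 10 to give the stilbene allylic alcohol (1R)-3-({5-[(E)-2-[3,5-bis(methoxymethoxy)phenyl]ethenyl]-2-(methoxymethoxy)phenyl}methyl)-2,4,4-trimethylcyclohex-2-en-1-ol F1. This is formylated (acetic formic anhydride, pyridine, 0 °C) to the corresponding allylic formate F2. Pd(OAc)2/PBu3 (5 mol %, THF, rt → 65 °C) should then ionise the formate with inversion to a π-allyl complex of divalent palladium; decarboxylation gives a palladium hydride, and reductive elimination delivers hydride from the metal face to the more substituted, benzyl-bearing terminus (hydrogenolysis of an allylic formate, Tsuji–Trost type). Hydrogen again arrives anti to the original oxygen, so 20 results directly. The coupling is placed first so that no aryl bromide is present during the palladium/formate step.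

Step 5. Wurtz-type homocoupling during magnesium insertion, or deprotonation of the vinylogous ester instead of 1,2-addition at its hindered carbonyl, could starve the addition. Fallback (sets out from 6 and 9, returns at 12): the bond is made by cross-coupling at an sp2 carbon instead of carbonyl addition. Deprotonation of 6 at its only acidic position (the ring CH2 next to the enol ether carbon; LDA, THF, −78 °C) and O-sulfonylation with N-phenylbis(trifluoromethanesulfonimide) should give 3-(2-methylpropoxy)-2,6,6-trimethylcyclohexa-1,3-dien-1-yl trifluoromethanesulfonate F3. Zinc dust/LiCl (THF, rt) converts 9 into {[5-bromo-2-(methoxymethoxy)phenyl]methyl}zinc chloride F4. Negishi coupling (Pd(PPh3)4, 5 mol %, THF, rt, where the dienyl triflate should react ahead of the electron-rich aryl bromide) gives the dienol ether 4-bromo-1-(methoxymethoxy)-2-{[3-(2-methylpropoxy)-2,6,6-trimethylcyclohexa-1,3-dien-1-yl]methyl}benzene F5. Brief 1 M HCl in THF hydrolyses it to 12.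

Step 1. Oligomerisation of the vinyl ketone under the Lewis acid or the base, and intermolecular condensation of the enolates in competition with ring closure, could lower the throughput. Fallback (sets out from 2, returns at 5): acid-catalysed Robinson annulation of 2 with 2-methylpropanal (catalytic H2SO4, toluene, reflux with azeotropic removal of water) makes the same two ring bonds in one operation and gives 2,4,4-trimethylcyclohex-2-en-1-one F6. Weitz–Scheffer epoxidation (H2O2, NaOH, MeOH, 0 °C) gives racemic 1,5,5-trimethyl-7-oxabicyclo[4.1.0]heptan-2-one F7. Isomerisation of the α,β-epoxy ketone to the 1,3-diketone with catalytic Pd(PPh3)4 (zerovalent palladium) and 1,2-bis(diphenylphosphino)ethane in toluene at 100 °C returns 5.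

**Further compounds**
F1 | step 7 | (1R)-3-({5-[(E)-2-[3,5-bis(methoxymethoxy)phenyl]ethenyl]-2-(methoxymethoxy)phenyl}methyl)-2,4,4-trimethylcyclohex-2-en-1-ol | O[C@@H]1CCC(C)(C)C(Cc2cc(/C=C/c3cc(OCOC)cc(OCOC)c3)ccc2OCOC)=C1C
F2 | step 7 | (1R)-3-({5-[(E)-2-[3,5-bis(methoxymethoxy)phenyl]ethenyl]-2-(methoxymethoxy)phenyl}methyl)-2,4,4-trimethylcyclohex-2-en-1-yl formate | O=CO[C@@H]1CCC(C)(C)C(Cc2cc(/C=C/c3cc(OCOC)cc(OCOC)c3)ccc2OCOC)=C1C
F3 | step 5 | 3-(2-methylpropoxy)-2,6,6-trimethylcyclohexa-1,3-dien-1-yl trifluoromethanesulfonate | CC1=C(OS(=O)(=O)C(F)(F)F)C(C)(C)CC=C1OCC(C)C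
F4 | step 5 | {[5-bromo-2-(methoxymethoxy)phenyl]methyl}zinc chloride | Cl[Zn]Cc1cc(Br)ccc1OCOC
F5 | step 5 | 4-bromo-1-(methoxymethoxy)-2-{[3-(2-methylpropoxy)-2,6,6-trimethylcyclohexa-1,3-dien-1-yl]methyl}benzene | CC1=C(Cc2cc(Br)ccc2OCOC)C(C)(C)CC=C1OCC(C)C
F6 | step 1 | 2,4,4-trimethylcyclohex-2-en-1-one | CC1=CC(C)(C)CCC1=O
F7 | step 1 | 1,5,5-trimethyl-7-oxabicyclo[4.1.0]heptan-2-one (racemic, cis-fused epoxide) | CC12OC1C(C)(C)CCC2=O
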